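(The numbers in the tables are simulated on assumed constants, noise included.)

Target counted per catalyst and per minute is what I carry here: percent of target, over mol% of catalyst, over minutes, which is a turnover frequency.

| setting | midnight | autumn | Tuesday's | Monday's |
|---|---|---|---|---|
| starting material | 0.25 M | 0.25 M | 0.25 M | 0.25 M |
| second substrate | 2 equiv | 2 equiv | 2.00 equiv | 2.00 equiv |
| protic impurity | 0.025 M | 0.025 M | 0.0250 M | 0.0250 M |
| free catalyst | 0.81 mol% | 3 mol% | 1.2 mol% | 3.9 mol% |
| temperature | −35 °C | −24 °C |  |  |
| remark | run made earlier | run made earlier | at −20 °C throughout | at −20 °C until 2.0 min, from then on at −40 °C |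
| time |  |  | 6.0 min | 4.0 min |

- midnight (time / min: target / %, starting material / %): 0.667: 1.3, 99.5; 2.00: 0, 97.8; 4.00: 4.9, 98.0; 6.00: 4.2, 96.0; 8.00: 5.0, 94.8
- autumn (time / min: target / %, starting material / %): 0.833: 4.7, 93.3; 1.50: 9.6, 90.1; 2.50: 17.2, 84.4; 3.00: 16.2, 81.3; 4.00: 21.7, 77.2

(scatter of a reading: 1 percentage point)

1. which one finishes higher in amount of target, in percent of the starting material charged ("neither" within 2 percentage points) (Tuesday's / Monday's / neither)
2. amount of target at the end, in percent of the starting material charged, Tuesday's
3. amount of target at the end, in percent of the starting material charged, Monday's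

The autumn run gives 1.88 min⁻¹ at its first reading and 1.81 min⁻¹ at its last, so its line is straight within the scatter of 1 percentage point. The midnight run gives 0.772 min⁻¹, though its 5.0% of target carries that same scatter. Both runs change loading and temperature together, so I assume that target follows loading and that each degree multiplies the frequency by the same factor. That gives 2.46 min⁻¹ at −20 °C, the warm turnover frequency, and 0.524 min⁻¹ at −40 °C.

Now the settings, one at a time. Loading: Monday's carries 3.25 times the catalyst of Tuesday's, and by hand its target rises in step. Time: Tuesday's has 3.00 times the warm minutes of Monday's, which is less than the gain from loading. The warm parts therefore stand close, with 19.2% for Monday's against 17.7% for Tuesday's. Temperature: the cold frequency is lower, yet Monday's cold 2.00 min still add 4.09%. I commit to 23.3% for Monday's, higher than Tuesday's, and by hand the cold stage adds more to that lead than the warm parts do.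

The forecast, whose figures differ a little from mine, gives Tuesday's 19.5% and Monday's 24%, so Monday's ahead, and notes that “A lower catalyst order would raise Tuesday's figure”.

The flask gives Tuesday's 15.3% and Monday's 21.6%, so Monday's ends higher by 6.3 points, clear of the 2 points margin.

    catalyst intermediate A → free catalyst + target (k = 0.410 s⁻¹, Ea = 61.0 kJ mol⁻¹)
    free catalyst + target → spent catalyst (k = 0.260 M⁻¹ s⁻¹, Ea = 47.0 kJ mol⁻¹)
    second substrate + free catalyst ⇌ catalyst intermediate B (K = 2.10 M⁻¹, k = 1.70 M⁻¹ s⁻¹, Ea = 51.0 kJ mol⁻¹, ΔH = −3.00 kJ mol⁻¹)
    second substrate + protic impurity → quenched substrate (k = 0.210 M⁻¹ s⁻¹, Ea = 51.0 kJ mol⁻¹)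
    starting material + free catalyst ⇌ catalyst intermediate A (K = 1.60 M⁻¹, k = 1.50 M⁻¹ s⁻¹, Ea = 48.0 kJ mol⁻¹, ΔH = −30.0 kJ mol⁻¹)
    catalyst intermediate B → free catalyst + second product (k = 0.220 s⁻¹, Ea = 58.0 kJ mol⁻¹)
    (constants at −20 °C)

Monday's warm stage works out at 2.50 min⁻¹ against my 2.46 min⁻¹. Part of what holds Monday's target down is the reverse step, catalyst intermediate A to starting material and free catalyst. With that step removed, Monday's ends at 42.4% instead of 21.6%, a larger effect than removing the step to spent catalyst or the change of temperature. For the neighbour, Monday's recipe at 1.0 M of starting material, my frequency has no [starting material] in it, so the reckoning stays at 23.3%. The computed flask gives 26.5%.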